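## The problem

Compound 26 is a 5,7-dimethoxyphthalide whose C3 is joined through six methylene groups to C2 of a 7-methyl-1,6-dioxaspiro[4.4]nonane; the arene and the spiroketal are far apart, so the molecule is best made from one aromatic and one chiral aliphatic building block. It has four stereocentres: C3 (R) of the lactone, and C2 (S), C5 (R) and C7 (S) of the spiroketal, with each alkyl group anti to the oxygen of the other ring. C2 and C7 are secondary carbinol carbons and can be bought as epoxides. C3 lies six CH2 groups from C2, so nothing in the substrate can control it and a reagent or catalyst must. C5 is the awkward centre: both rings are five-membered, the anomeric preference is weak, C2 and C7 steer C5 only feebly, and any acid met later can scramble it. The groups that will not stand rough treatment are the spiroketal (Brønsted and Lewis acids), the lactone with its benzylic C3–O bond (hydroxide, hydrogenolysis), the aryl methyl ethers (strong Lewis acids) and the enol lactone that precedes the target. The feature that makes the key step possible is in the benzene ring: C3a and C7a are neighbours, C3a carries C3, C7a carries the C1 carboxyl carbon, and C7a is flanked on its other side by the C7 methoxy group. That 1,2,3,5-pattern is what results when a carbon nucleophile and then carbon dioxide add across the triple bond of 3,5-dimethoxybenzyne, the methoxy group next to the triple bond sending the nucleophile to the remote carbon.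

## Retrosynthesis

**26 to 25.** The C3–H and C1'–H bonds are removed first, so that 26 becomes the hydrogenation product of the (Z)-3-alkylidenephthalide 25. The neighbouring cuts (C3–C1' by asymmetric alkyl addition to an aldehyde, or C3–H by reduction of an aryl ketone) need a functionalised organometallic or an extra carbonyl intermediate. The enol lactone arises directly from the key-step product, and catalytic hydrogenation of this substrate class by iridium phosphine–oxazoline complexes is established. The precursor has one stereocentre fewer. The forward step must deliver hydrogen to one face under catalyst control, without hydrogenolysis of the benzylic C–O bond and without disturbing C5.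

**25 to 24.** The lactone C3–O2 bond is cut, giving the 2-alkynylbenzoic acid 24. The forward reaction is an isomerisation, needs no activation of the acid and fixes the alkene geometry by anti addition. It must close 5-exo-dig and not 6-endo-dig to an isocoumarin.

**24 to 3, 18 and 19 (key disconnection).** The C3a–C3 and C7a–C1 bonds are cut together, so that 24 falls apart into aryne 22 (made from bromo triflate 3), the acetylide 20 of alkyne 18, and carbon dioxide 19. A cross-coupling on a preformed ortho-halobenzoate would make only one of the two bonds and needs a tetrasubstituted arene that already carries the carboxyl group. Directed metalation of an alkynyl dimethoxybenzene would place the carboxyl between the two methoxy groups. The aryne route starts from a symmetrical phenol and lets the methoxy group decide where each new substituent goes. The precursors are much simpler, a two-step arene and an alkyne that holds all of the aliphatic complexity. The forward step needs regioselective acetylide addition, capture of the aryne by the acetylide and not by butyllithium or the product aryllithium 23, and clean carboxylation.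

**3 to 2 to 1.** The S–O bond of the triflate and the C–Br bond are cut, leading back to 3,5-dimethoxyphenol 1. The only demand is bromination ortho to the hydroxyl and not between the methoxy groups.

**18 to 17 to 16 to 15.** The terminal alkyne carbon is removed (one-carbon homologation of aldehyde 17). The aldehyde is traced to alcohol 16 and this to terminal alkene 15. The alkene is chosen because it is inert to the organolithium and acid chemistry used to assemble the spiroketal and is converted to the alkyne under neutral or basic conditions only.

**15 to 12 (through 13 and 14).** Both C5–O bonds are cut, giving keto diol 13, which is carried in masked form as the dihydroxy hydrazone 12. In the forward direction C5 forms under thermodynamic control with little bias, so the (5S) epimer 14 is expected beside 15. It interconverts with 15 under the same acid and is sent back through that equilibrium, which the plan accepts for the sake of a two-step spiroketal assembly.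

**12 to 9, 10 and 8.** The C3–C4 and C6–C7 bonds of 12 (C8–C9 and C3–C4 of the spiroketal) are cut. Acetone dimethylhydrazone 9 serves as a two-sided linchpin between (S)-propylene oxide 10 and epoxide 8. Each carbinol centre arrives ready-made and no redox or protecting-group steps are needed, unlike aldol or alkyne-based routes to the same keto diol. The forward step needs the second deprotonation at the remaining methyl group and attack at the primary epoxide carbons only.

**8 to 7 to 4 and 5.** The epoxide C–O bond and then the C3–C4 bond of chlorohydrin 7 are cut, leading to (S)-epichlorohydrin 5 and the Grignard reagent 6 from 5-bromopent-1-ene 4. Kinetic resolution of the racemic epoxide would discard half the material; this route takes the configuration from a cheap chiral C3 unit.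

## Roads not taken

Alternative 1: kinetic epoxide-opening spirocyclisation. The C5–O6 bond is cut, leading to the cyclic enol ether A1, which carries the C2 chain and the hydroxybutyl tether. In the forward step dimethyldioxirane would oxidise the C4=C5 bond of A1 from the face opposite the C2 chain, and Ti(OiPr)4 would then guide the tethered hydroxyl onto C5 with retention to give A2.
- Merit: C5 is fixed by a stereospecific event and not left to an equilibrium without bias. In this respect the road is better than the chosen plan, which forms 15 together with 14.
- Weak points: the facial selectivity rests on a C2 substituent 1,3 to the alkene on a nearly flat five-membered ring. The retentive cyclisation is best established on six-membered enol ethers. A2 carries a C4 hydroxyl that the target lacks, and its removal (Barton–McCombie deoxygenation to 15) costs two steps beside an acid-labile ketal. A1 itself needs a multistep synthesis.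
- Comparison: the chosen plan sets brevity against this stereocontrol (two steps from the epoxides to 15), and 14 is returned to 15 by acid, not lost. Alternative 1 does not address the arene or C3.

Alternative 2: biomimetic folding of a triketide to the resorcylate. The C3a–C7a bond of the arene is cut, leading to the open-chain diketo dioxinone A3. Triethylamine would induce the dioxinone α-carbon to add to the ketone next to the silyloxy carbon, and dehydration would give the benzodioxinone A4.
- Merits: the arene forms under mild base with no regiochemical question, and C3 enters as a discrete carbinol that can be checked before the ring is built. Here the road is at least as good as the chosen plan, which depends on one late catalyst-controlled hydrogenation for C3.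
- Weak points: the C3 carbinol of A3 is α to the ketone that must react under amine base, so its configuration is at risk by enolisation. A3 requires several C-acylation steps on a spiroketal-bearing fragment. A4 has a free phenol, an acetonide-masked salicylate and a silyl ether, so about four more steps (two methylations, acetonide opening, desilylation with lactonisation) are needed to reach 26.
- Comparison: the chosen plan buys the arene with both methyl ethers in place and needs two steps after its key step. Against the earlier fixing of C3 it sets a precedented asymmetric hydrogenation with a transfer-hydrogenation fallback.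

Alternative 3: acetone hydrazone linchpin as the strategic step. The two C–C bonds flanking the future ketal carbon are cut. In one flask the azaenolate of acetone dimethylhydrazone opens (S)-propylene oxide and, after a second deprotonation, the chain epoxide, giving A5.
- Merits: three components, no protecting groups, both carbinol centres from epoxides. Nothing better is available for this part, and the chosen route uses the same operation as step 5; A5 is identical with 12.
- Weak points as a strategy: it puts the main effort where purchased chirality already solves the problem, leaves C5 to equilibrium as the chosen plan does, and offers nothing for the arene, the union of the halves or C3.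
- Comparison: the chosen plan keeps this construction as a supporting step and reserves its key step for the two arene C–C bonds.

Key step: step 10

Assumption: the antipode of the phosphine–oxazoline ligand that gives the (3R) lactone from a (Z)-3-alkylidenephthalide is settled on a simple model substrate before step 12; that antipode is meant wherever the ligand is named.

## Route

Step 1
Reactants: 1 3,5-dimethoxyphenol
Product: 2 2-bromo-3,5-dimethoxyphenol
Conditions: NBS (1.0 equiv), CH2Cl2, −78 °C to rt
Reagents that add atoms: N-bromosuccinimide, O=C1CCC(=O)N1Br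
Why: Electrophilic aromatic bromination; at low temperature in a non-polar solvent the position ortho to the free hydroxyl should be favoured, and the 4-bromo isomer expected as minor product is removed by chromatography.

Step 2
Reactants: 2 2-bromo-3,5-dimethoxyphenol
Product: 3 2-bromo-3,5-dimethoxyphenyl trifluoromethanesulfonate
Conditions: Tf2O, pyridine, CH2Cl2, 0 °C
Reagents that add atoms: trifluoromethanesulfonic anhydride, O=S(=O)(OS(=O)(=O)C(F)(F)F)C(F)(F)F
Why: O-Sulfonylation of a phenol; the ortho bromine does not hinder triflation and the product has halogen and leaving group on adjacent carbons as an aryne precursor requires.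

Step 3
Reactants: 4 5-bromopent-1-ene; 5 (S)-epichlorohydrin
Product: 7 (2S)-1-chlorooct-7-en-2-ol, via pent-4-enylmagnesium bromide 6 (not isolated)
Conditions: 4, Mg, THF, rt; then CuI (10 mol%), 5, THF, −40 to 0 °C; aq. NH4Cl
Reagents that add atoms: none
Why: Copper-catalysed Grignard opening of a terminal epoxide at its CH2 carbon, which is faster than displacement of chloride; the stereocentre is not touched, so 7 keeps the configuration of 5.

Step 4
Reactants: 7 (2S)-1-chlorooct-7-en-2-ol
Product: 8 (2S)-2-(hex-5-en-1-yl)oxirane
Conditions: NaOH (powdered), Et2O, rt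
Reagents that add atoms: none
Why: Intramolecular Williamson ether synthesis of a chlorohydrin; the alkoxide displaces chloride at the primary carbon, so the carbinol configuration is retained.

Step 5
Reactants: 9 acetone N,N-dimethylhydrazone; 10 (S)-propylene oxide; 8 (2S)-2-(hex-5-en-1-yl)oxirane
Product: 12 (2S,8S)-5-(2,2-dimethylhydrazinylidene)tetradec-13-ene-2,8-diol, via lithium alkoxide of the mono-adduct 11 (not isolated)
Conditions: 9 (1.1 equiv), n-BuLi (1.1 equiv), THF, −78 to 0 °C; 10 (1.05 equiv), 0 °C; n-BuLi (1.1 equiv), −78 to 0 °C; 8 (1.0 equiv), 0 °C to rt; H2O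
Reagents that add atoms: none
Why: Azaenolate alkylation of a ketone dimethylhydrazone by terminal epoxides, run twice in one flask; the second deprotonation occurs at the remaining methyl group (the less substituted α-carbon), and both epoxides are opened at their primary carbons, so C2 and C8 of 12 come unchanged from 10 and 8.

Step 6
Reactants: 12 (2S,8S)-5-(2,2-dimethylhydrazinylidene)tetradec-13-ene-2,8-diol
Product: 15 (2S,5R,7S)-2-(hex-5-en-1-yl)-7-methyl-1,6-dioxaspiro[4.4]nonane, via keto diol 13 (not isolated), via (5S) spiroketal epimer 14 (not isolated)
Conditions: 1 M aq. HCl, THF, rt; chromatography; fractions holding 14 returned uncharacterised to 1 M aq. HCl, THF, rt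
Reagents that add atoms: none
Why: Acid hydrolysis of the dimethylhydrazone frees keto diol 13, whose two γ-hydroxyl groups close onto the ketone (hydrazone hydrolysis with thermodynamic spiroketalisation); C2 and C7 are fixed, C5 equilibrates through the ring-opened oxocarbenium ion with little anomeric bias, so the (5S) epimer 14 forms in comparable amount beside 15 and is sent back through the same acid equilibrium as crude fractions until it has been converted into 15.

Step 7
Reactants: 15 (2S,5R,7S)-2-(hex-5-en-1-yl)-7-methyl-1,6-dioxaspiro[4.4]nonane
Product: 16 6-[(2S,5R,7S)-7-methyl-1,6-dioxaspiro[4.4]nonan-2-yl]hexan-1-ol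
Conditions: 9-BBN, THF, 0 °C to rt; then aq. NaOH, H2O2, 0 °C
Reagents that add atoms: hydrogen peroxide, OO
Why: Anti-Markovnikov hydroboration–oxidation of a terminal alkene; the medium stays neutral to basic, so C5 is not disturbed.

Step 8
Reactants: 16 6-[(2S,5R,7S)-7-methyl-1,6-dioxaspiro[4.4]nonan-2-yl]hexan-1-ol
Product: 17 6-[(2S,5R,7S)-7-methyl-1,6-dioxaspiro[4.4]nonan-2-yl]hexanal
Conditions: n-Pr4NRuO4 (5 mol%), NMO, 4 Å molecular sieves, CH2Cl2, rt
Reagents that add atoms: none
Why: Ley–Griffith oxidation of a primary alcohol to the aldehyde; the conditions are non-acidic and stop at the aldehyde in the absence of water.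

Step 9
Reactants: 17 6-[(2S,5R,7S)-7-methyl-1,6-dioxaspiro[4.4]nonan-2-yl]hexanal
Product: 18 (2S,5R,7S)-2-(hept-6-yn-1-yl)-7-methyl-1,6-dioxaspiro[4.4]nonane
Conditions: dimethyl (1-diazo-2-oxopropyl)phosphonate, K2CO3, MeOH, 0 °C to rt
Reagents that add atoms: dimethyl (1-diazo-2-oxopropyl)phosphonate, COP(=O)(OC)C(=[N+]=[N-])C(C)=O
Why: Ohira–Bestmann variant of the Seyferth–Gilbert homologation; the aldehyde has no stereocentre at its α-carbon and the mild carbonate base leaves the spiroketal alone.

Step 10
Reactants: 18 (2S,5R,7S)-2-(hept-6-yn-1-yl)-7-methyl-1,6-dioxaspiro[4.4]nonane; 3 2-bromo-3,5-dimethoxyphenyl trifluoromethanesulfonate; 19 carbon dioxide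
Product: 24 2-{7-[(2S,5R,7S)-7-methyl-1,6-dioxaspiro[4.4]nonan-2-yl]hept-1-yn-1-yl}-4,6-dimethoxybenzoic acid, via lithium acetylide 20 (not isolated), via ortho-lithio aryl triflate 21 (not isolated), via 3,5-dimethoxybenzyne 22 (not isolated), via aryllithium adduct 23 (not isolated)
Conditions: 18, n-BuLi (1.0 equiv), THF, −78 to 0 °C; 3 (1.2 equiv), −78 °C; n-BuLi (1.2 equiv) added slowly, −78 °C; CO2 (g), −78 °C to rt; cold 0.5 M HCl to pH 3
Reagents that add atoms: none
Why: n-BuLi first converts 18 into acetylide 20; with 3 then present, slowly added n-BuLi exchanges the bromine between the methoxy and triflate groups to give 21, which expels lithium triflate at −78 °C and forms aryne 22. The closest known reaction type is the addition of lithium acetylides and other organolithiums to 3-alkoxyarynes with electrophilic capture of the resulting ortho-alkoxy aryllithium. Acetylide 20 attacks the aryne carbon remote from the flanking methoxy group (future C3a) and forms the C3a–C3 bond, because the inductively withdrawing oxygen makes that carbon the more electrophilic terminus and places the new carbanion ortho to oxygen, where induction and O–Li coordination stabilise it; the second methoxy group, meta to the attacked carbon, has little influence. Aryllithium 23 (future C7a) is then carboxylated by 19, forming the C7a–C1 bond, and cold dilute acid liberates 24. No ring closes and no stereocentre is formed in this step. The selectivities needed are regioselectivity at the aryne, secured by the methoxy group next to the triple bond, and chemoselectivity in aryne capture, secured by having 20 present in bulk while n-BuLi is kept at low stationary concentration and consumed by the faster bromine–lithium exchange. The spiroketal is inert to organolithiums and carbon dioxide, and the short cold acidification is kept milder than what epimerises C5.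

Step 11
Reactants: 24 2-{7-[(2S,5R,7S)-7-methyl-1,6-dioxaspiro[4.4]nonan-2-yl]hept-1-yn-1-yl}-4,6-dimethoxybenzoic acid
Product: 25 (3Z)-5,7-dimethoxy-3-{6-[(2S,5R,7S)-7-methyl-1,6-dioxaspiro[4.4]nonan-2-yl]hexylidene}-2-benzofuran-1(3H)-one
Conditions: DBU (1.0 equiv), MeCN, 80 °C
Reagents that add atoms: none
Why: Base-promoted 5-exo-dig cycloisomerisation of a 2-alkynylbenzoic acid; the carboxylate adds to the aryl-bound alkyne carbon with anti protonation, which gives the Z alkene, and basic conditions favour the exo closure over the 6-endo isocoumarin pathway typical of acid catalysis.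

Step 12
Reactants: 25 (3Z)-5,7-dimethoxy-3-{6-[(2S,5R,7S)-7-methyl-1,6-dioxaspiro[4.4]nonan-2-yl]hexylidene}-2-benzofuran-1(3H)-one
Product: 26 (3R)-5,7-dimethoxy-3-{6-[(2S,5R,7S)-7-methyl-1,6-dioxaspiro[4.4]nonan-2-yl]hexyl}-2-benzofuran-1(3H)-one
Conditions: [Ir(cod)Cl]2 (1 mol%), tBu-PHOX (2.2 mol%, antipode as fixed in the assumption), NaB[3,5-(CF3)2C6H3]4 (2.5 mol%), H2 (20 bar), CH2Cl2, rt
Reagents that add atoms: none
Why: Iridium phosphine–oxazoline catalysed asymmetric hydrogenation of a 3-alkylidenephthalide (an exocyclic enol ester); the single Z isomer and the chiral catalyst determine the face of hydrogen delivery and so set C3 (R), the distant spiroketal centres having no influence, and a homogeneous iridium catalyst should not cleave the benzylic C–O bond.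

## Compound list

1 | 3,5-dimethoxyphenol | COc1cc(O)cc(OC)c1 | starting material
2 | 2-bromo-3,5-dimethoxyphenol | COc1cc(O)c(Br)c(OC)c1 | intermediate
3 | 2-bromo-3,5-dimethoxyphenyl trifluoromethanesulfonate | COc1cc(OC)c(Br)c(OS(=O)(=O)C(F)(F)F)c1 | intermediate
4 | 5-bromopent-1-ene | C=CCCCBr | starting material
5 | (S)-epichlorohydrin [(2S)-2-(chloromethyl)oxirane] | ClC[C@@H]1CO1 | starting material
6 | pent-4-enylmagnesium bromide | C=CCCC[Mg]Br | intermediate
7 | (2S)-1-chlorooct-7-en-2-ol | ClC[C@@H](O)CCCCC=C | intermediate
8 | (2S)-2-(hex-5-en-1-yl)oxirane | C=CCCCC[C@H]1CO1 | intermediate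
9 | acetone N,N-dimethylhydrazone | CC(C)=NN(C)C | starting material
10 | (S)-propylene oxide [(2S)-2-methyloxirane] | C[C@H]1CO1 | starting material
11 | lithium (2S)-5-(2,2-dimethylhydrazinylidene)hexan-2-olate | C[C@H]([O-])CCC(C)=NN(C)C.[Li+] | intermediate
12 | (2S,8S)-5-(2,2-dimethylhydrazinylidene)tetradec-13-ene-2,8-diol | C=CCCCC[C@H](O)CCC(=NN(C)C)CC[C@H](C)O | intermediate
13 | (2S,8S)-2,8-dihydroxytetradec-13-en-5-one (keto diol) | C=CCCCC[C@H](O)CCC(=O)CC[C@H](C)O | intermediate
14 | (2S,5S,7S)-2-(hex-5-en-1-yl)-7-methyl-1,6-dioxaspiro[4.4]nonane (C5 epimer of 15, equilibrated in step 6) | C=CCCCC[C@H]1CC[C@]3(CC[C@H](C)O3)O1 | intermediate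
15 | (2S,5R,7S)-2-(hex-5-en-1-yl)-7-methyl-1,6-dioxaspiro[4.4]nonane | C=CCCCC[C@H]1CC[C@@]3(CC[C@H](C)O3)O1 | intermediate
16 | 6-[(2S,5R,7S)-7-methyl-1,6-dioxaspiro[4.4]nonan-2-yl]hexan-1-ol | OCCCCCC[C@H]1CC[C@@]3(CC[C@H](C)O3)O1 | intermediate
17 | 6-[(2S,5R,7S)-7-methyl-1,6-dioxaspiro[4.4]nonan-2-yl]hexanal | O=CCCCCC[C@H]1CC[C@@]3(CC[C@H](C)O3)O1 | intermediate
18 | (2S,5R,7S)-2-(hept-6-yn-1-yl)-7-methyl-1,6-dioxaspiro[4.4]nonane | C#CCCCCC[C@H]1CC[C@@]3(CC[C@H](C)O3)O1 | intermediate
19 | carbon dioxide | O=C=O | starting material
20 | lithium acetylide of 18 (lithium 7-[(2S,5R,7S)-7-methyl-1,6-dioxaspiro[4.4]nonan-2-yl]hept-1-yn-1-ide) | [Li]C#CCCCCC[C@H]1CC[C@@]3(CC[C@H](C)O3)O1 | intermediate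
21 | 2-lithio-3,5-dimethoxyphenyl trifluoromethanesulfonate | COc1cc(OC)c([Li])c(OS(=O)(=O)C(F)(F)F)c1 | intermediate
22 | 3,5-dimethoxybenzyne (1,2-didehydro-3,5-dimethoxybenzene) | COC1=CC(OC)=CC#C1 | intermediate
23 | (2,4-dimethoxy-6-{7-[(2S,5R,7S)-7-methyl-1,6-dioxaspiro[4.4]nonan-2-yl]hept-1-yn-1-yl}phenyl)lithium | COc1cc(OC)c([Li])c(c1)C#CCCCCC[C@H]1CC[C@@]3(CC[C@H](C)O3)O1 | intermediate
24 | 2-{7-[(2S,5R,7S)-7-methyl-1,6-dioxaspiro[4.4]nonan-2-yl]hept-1-yn-1-yl}-4,6-dimethoxybenzoic acid | COc1cc(OC)c(C(=O)O)c(c1)C#CCCCCC[C@H]1CC[C@@]3(CC[C@H](C)O3)O1 | intermediate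
25 | (3Z)-5,7-dimethoxy-3-{6-[(2S,5R,7S)-7-methyl-1,6-dioxaspiro[4.4]nonan-2-yl]hexylidene}-2-benzofuran-1(3H)-one | COc1cc(OC)c2c(c1)/C(=C/CCCCC[C@H]1CC[C@@]3(CC[C@H](C)O3)O1)OC2=O | intermediate
26 | (3R)-5,7-dimethoxy-3-{6-[(2S,5R,7S)-7-methyl-1,6-dioxaspiro[4.4]nonan-2-yl]hexyl}-2-benzofuran-1(3H)-one | COc1cc(OC)c2c(c1)[C@@H](CCCCCC[C@H]1CC[C@@]3(CC[C@H](C)O3)O1)OC2=O | target

## Step count and least certain steps

Total: 12 steps. Longest linear sequence: 10 steps (steps 3 to 12, from 5-bromopent-1-ene and (S)-epichlorohydrin). The aryne precursor needs 2 steps and joins at step 10.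

**Step 10 (key step).** The aryne may be captured by butyllithium or by the product aryllithium instead of the acetylide, which would cost the valuable alkyne and give butylated or biaryl acids that are hard to remove. Attack of butyllithium at the triflate sulfur is a further loss. The cause is that three carbanions compete for a short-lived electrophile. Fallback, from 18 back to 24: Sonogashira coupling of 18 with 2-bromo-4,6-dimethoxybenzaldehyde F1 (Pd(PPh3)2Cl2, CuI, Et3N, 60 °C) should give 2,4-dimethoxy-6-alkynylbenzaldehyde F2, and Pinnick oxidation (NaClO2, NaH2PO4, 2-methylbut-2-ene, t-BuOH/H2O) converts it into 24. The aryne is replaced by a palladium-catalysed coupling on an arene that already carries the carbonyl carbon.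

**Step 6.** C5 forms without a useful thermodynamic preference, and two non-polar epimers that differ only at the ketal carbon may not separate on silica, so material throughput and purity at C5 are both at risk. Fallback, from the unseparated mixture of 15 and 14 back to 16: the mixture is hydroborated as in step 7 to give 16 together with its (5S) epimer, 6-[(2S,5S,7S)-7-methyl-1,6-dioxaspiro[4.4]nonan-2-yl]hexan-1-ol F3. Acylation with 3,5-dinitrobenzoyl chloride and pyridine gives the 3,5-dinitrobenzoate of 16 F4 and the 3,5-dinitrobenzoate of the epimer F5. These UV-active, potentially crystalline esters are separated by crystallisation or chromatography. Methanolysis of F4 (K2CO3, MeOH) returns 16. F5 is methanolysed, re-equilibrated with acid and recycled.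

**Step 12.** Facial selectivity may be insufficient on this 7-methoxy-substituted enol lactone. The acidic iridium hydride intermediates may also epimerise C5 in the last step, when no recycling is possible. Fallback, from 25 back to 26: aqueous NaOH in THF opens the enol lactone to 2,4-dimethoxy-6-acylbenzoic acid (keto acid) F6. MeI and K2CO3 in DMF give the methyl keto ester F7. Noyori asymmetric transfer hydrogenation (RuCl[(R,R)-TsDPEN](p-cymene), HCO2H–Et3N with the amine in excess) should give the (R)-hydroxy ester F8, which lactonises to 26 with loss of methanol. C3 is then set by ketone reduction in a buffered medium, not by alkene hydrogenation.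

**Step 1.** Bromination may occur between the two methoxy groups (para to the hydroxyl) as well as ortho to the hydroxyl, because all free positions of the ring are activated. Fallback, from 1 back to 2: carbamoylation (ClCONEt2, K2CO3, MeCN) gives 3,5-dimethoxyphenyl diethylcarbamate F9. Directed ortho-metalation (s-BuLi, TMEDA, THF, −78 °C) occurs between the carbamate and the neighbouring methoxy group, and quenching with BrCCl2CCl2Br gives 2-bromo-3,5-dimethoxyphenyl diethylcarbamate F10. Hydrolysis (NaOH, EtOH, reflux) gives 2. The position of bromine is then fixed by the directing group and not by electrophilic preference.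

**Step 5.** In the one-flask sequence, incomplete consumption of the first epoxide or of the first azaenolate would give symmetrical bis-adducts and mono-adducts of 8, and the lithium alkoxide may slow the second deprotonation. Fallback, from 9 and 10 back to 15: the first alkylation is worked up to isolate (2S)-5-(2,2-dimethylhydrazinylidene)hexan-2-ol F11, which is silylated (Et3SiCl, imidazole, CH2Cl2) to its triethylsilyl ether F12. Deprotonation (LiN(i-Pr)2, THF, 0 °C) and addition of 8 give the mono-silylated dihydroxy hydrazone F13. Treatment with 1 M aq. HCl in THF removes the silyl group, hydrolyses the hydrazone and closes the spiroketal to 15 (with 14, handled as in step 6). The three-component flask is replaced by a stepwise, protected sequence.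

Further compounds

F1 | step 10 | 2-bromo-4,6-dimethoxybenzaldehyde | COc1cc(OC)c(C=O)c(Br)c1
F2 | step 10 | 2,4-dimethoxy-6-{7-[(2S,5R,7S)-7-methyl-1,6-dioxaspiro[4.4]nonan-2-yl]hept-1-yn-1-yl}benzaldehyde | COc1cc(OC)c(C=O)c(c1)C#CCCCCC[C@H]1CC[C@@]3(CC[C@H](C)O3)O1
F3 | step 6 | 6-[(2S,5S,7S)-7-methyl-1,6-dioxaspiro[4.4]nonan-2-yl]hexan-1-ol | OCCCCCC[C@H]1CC[C@]3(CC[C@H](C)O3)O1
F4 | step 6 | 6-[(2S,5R,7S)-7-methyl-1,6-dioxaspiro[4.4]nonan-2-yl]hexyl 3,5-dinitrobenzoate | O=C(OCCCCCC[C@H]1CC[C@@]3(CC[C@H](C)O3)O1)c1cc(cc(c1)[N+](=O)[O-])[N+](=O)[O-]
F5 | step 6 | 6-[(2S,5S,7S)-7-methyl-1,6-dioxaspiro[4.4]nonan-2-yl]hexyl 3,5-dinitrobenzoate | O=C(OCCCCCC[C@H]1CC[C@]3(CC[C@H](C)O3)O1)c1cc(cc(c1)[N+](=O)[O-])[N+](=O)[O-]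
F6 | step 12 | 2,4-dimethoxy-6-{7-[(2S,5R,7S)-7-methyl-1,6-dioxaspiro[4.4]nonan-2-yl]heptanoyl}benzoic acid | COc1cc(OC)c(C(=O)O)c(c1)C(=O)CCCCCC[C@H]1CC[C@@]3(CC[C@H](C)O3)O1
F7 | step 12 | methyl 2,4-dimethoxy-6-{7-[(2S,5R,7S)-7-methyl-1,6-dioxaspiro[4.4]nonan-2-yl]heptanoyl}benzoate | COC(=O)c1c(OC)cc(OC)cc1C(=O)CCCCCC[C@H]1CC[C@@]3(CC[C@H](C)O3)O1
F8 | step 12 | methyl 2-{(1R)-1-hydroxy-7-[(2S,5R,7S)-7-methyl-1,6-dioxaspiro[4.4]nonan-2-yl]heptyl}-4,6-dimethoxybenzoate | COC(=O)c1c(OC)cc(OC)cc1[C@H](O)CCCCCC[C@H]1CC[C@@]3(CC[C@H](C)O3)O1
F9 | step 1 | 3,5-dimethoxyphenyl diethylcarbamate | CCN(CC)C(=O)Oc1cc(OC)cc(OC)c1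
F10 | step 1 | 2-bromo-3,5-dimethoxyphenyl diethylcarbamate | CCN(CC)C(=O)Oc1cc(OC)cc(OC)c1Br
F11 | step 5 | (2S)-5-(2,2-dimethylhydrazinylidene)hexan-2-ol | C[C@H](O)CCC(C)=NN(C)C
F12 | step 5 | (2S)-5-(2,2-dimethylhydrazinylidene)-2-(triethylsilyloxy)hexane | C[C@H](O[Si](CC)(CC)CC)CCC(C)=NN(C)C
F13 | step 5 | (7S,13S)-10-(2,2-dimethylhydrazinylidene)-13-(triethylsilyloxy)tetradec-1-en-7-ol | C=CCCCC[C@H](O)CCC(=NN(C)C)CC[C@H](C)O[Si](CC)(CC)CC
A1 | alternative 1 | (2S)-4-[(5S)-5-(hex-5-en-1-yl)-4,5-dihydrofuran-2-yl]butan-2-ol | C=CCCCC[C@H]1CC=C(CC[C@H](C)O)O1
A2 | alternative 1 | (2S,4S,5R,7S)-2-(hex-5-en-1-yl)-7-methyl-1,6-dioxaspiro[4.4]nonan-4-ol | C=CCCCC[C@H]1C[C@H](O)[C@@]3(CC[C@H](C)O3)O1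
A3 | alternative 2 | 2,2-dimethyl-6-{(5R)-11-[(2S,5R,7S)-7-methyl-1,6-dioxaspiro[4.4]nonan-2-yl]-2,4-dioxo-5-(triethylsilyloxy)undecyl}-4H-1,3-dioxin-4-one | CC1(C)OC(=O)C=C(O1)CC(=O)CC(=O)[C@@H](CCCCCC[C@H]4CC[C@@]3(CC[C@H](C)O3)O4)O[Si](CC)(CC)CC
A4 | alternative 2 | 7-hydroxy-2,2-dimethyl-5-{(1R)-7-[(2S,5R,7S)-7-methyl-1,6-dioxaspiro[4.4]nonan-2-yl]-1-(triethylsilyloxy)heptyl}-4H-1,3-benzodioxin-4-one | CC1(C)OC(=O)c2c(O1)cc(O)cc2[C@@H](CCCCCC[C@H]4CC[C@@]3(CC[C@H](C)O3)O4)O[Si](CC)(CC)CC
A5 | alternative 3 | (2S,8S)-5-(2,2-dimethylhydrazinylidene)tetradec-13-ene-2,8-diol (identical with 12) | C=CCCCC[C@H](O)CCC(=NN(C)C)CC[C@H](C)O
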